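(Its constants were drawn at random within sensible limits; the result is computed.)

The number that opens this flask is 7.80, which is 2 times the pairing constant Kp (the equilibrium constant of enzyme + enzyme ⇌ resting dimer) times the charged catalyst Ct of 1.00 µM, and it is larger than 1, so I expect pairing of enzyme to matter.

    starting material + enzyme ⇌ complex (K1 = 44 L mol⁻¹, k1 = 7.8 × 10⁵ L mol⁻¹ s⁻¹)
    complex → enzyme + product (k2 = 53 s⁻¹)
    enzyme + enzyme ⇌ resting dimer (K3 = 3.9 × 10⁶ L mol⁻¹, k3 = 11000 L mol⁻¹ s⁻¹)

starting material 10 mM; enzyme 0.01 mol%

- where a step has two of a species, its rate is k times that concentration squared, and two are used at each turn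
- a form made of two catalysts counts as two
- charge of starting material (flask): 10 mM

1. the form that holds most of the catalyst when 20% of the starting material are converted (enzyme / resting dimer / complex)
2. its share of the catalyst then
3. factor on the rate of making product when 20% of the starting material are converted if enzyme is charged twice over
4. factor on the rate when 20% of the starting material are converted if enzyme is charged at 0.001 mol% instead

I write S for starting material, E for free enzyme and C for complex. I take the complex in steady state, C = E·S/Km, with Km = (koff + kcat)/kon = 22.8 mM, where kon and koff are the forward and back rate constants of the binding step and kcat is the rate constant of complex → enzyme + product. At 20% conversion S is 8.00 mM, so g = 1 + S/Km = 1.35. With the resting dimer at Kp·E·E, the catalyst balance reads Ct = g·E + 2·Kp·E·E. The rate is kcat·C, and S at this conversion is the same for each charge, so rate factors are ratios of E.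

I start from the square root of Ct/(2·Kp), which ignores every form but the dimer. Then I put each answer back by the Newton step E → (2·Kp·E·E + Ct)/(4·Kp·E + g).

| Ct | start | round 1 | round 2 | round 3 |
|---|---|---|---|---|
| 1.00 µM | 0.358 µM | 0.288 µM | 0.282 µM | 0.282 µM |
| 2.00 µM | 0.506 µM | 0.432 µM | 0.427 µM | 0.427 µM |
| 0.100 µM | 0.113 µM | 0.0642 µM | 0.0562 µM | 0.0559 µM |

In the bottom row the start exceeds the charge itself, so that guess is impossible, yet the rounds repair it. The last column is what I carry: the balance enzyme E*, the free enzyme at which the dimer stands at equilibrium and the complex at steady state.

The top row puts 61.9% of the catalyst in the resting dimer, the resting state. The middle row against the top gives a factor of 1.51, and the bottom row against the top gives 0.198.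

The forecast differs from my reckoning: it gives resting dimer at 59% with factors 1.67 and 0.185, holding that “a small transient remains”.

The simulation gives resting dimer at 59.2%, with enzyme at 30.2% and complex at 10.6%, and factors of 1.65 and 0.186.

Taking pairing away in both directions moves the apparent order in enzyme from 0.70 to 1.0. In this flask at 20% conversion, enzyme reads 30.2%, higher than the 28.2% that E* gives, and the resting dimer is still climbing, from 53.8% at 2.50 min to 60.7% at 5.00 min. For the flask charged at 0.001 mol%, its E* of 0.0559 µM over the enzyme read in this flask gives 0.185, and that flask's simulated factor is 0.186.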